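**Assumptions.** The target has no stereocentres, so there is no enantiomer issue. I read the SMILES as the neutral, free-acid depiction of the sulfate monoester. The route carries the sulfate as a tetrabutylammonium (TBA) salt and protonates it in the last step.

## Retrosynthetic overview
- The target comes from global hydrogenolysis of a tetra-O-benzyl flavone 6-O-sulfate. The sulfate is carried through the whole route as an inert TBA salt, so no late selective sulfation of a polyphenol is needed.
- The γ-pyrone (ring C) is formed last, in one operation. A Pd-catalysed carbonylative Sonogashira coupling of an o-iodophenol with an aryl alkyne and CO gives an o-hydroxyaryl ynone, which closes by 6-endo oxa-Michael addition. CO supplies C4, and the alkyne supplies C2, C3 and ring B.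
- The o-iodophenol comes from iodinating a hydroquinone mono-sulfate. That sulfate is made by Elbs persulfate para-hydroxylation of 3,5-bis(benzyloxy)phenol. This puts the O-SO3⁻ at the future C6, para to the future ring oxygen and flanked by the 5- and 7-oxygens, in one step from phloroglucinol.
- Ring formation order: ring A is the pre-existing benzene, ring B is attached through the alkyne, and ring C is closed in the penultimate C–C/C–O bond-forming step.

## Route

**Step 1**
Reactants: 1 phloroglucinol; 2 benzyl bromide (2.0 equiv)
Product: 3 3,5-bis(benzyloxy)phenol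
Conditions: BnBr, K2CO3, acetone, reflux. Separate the di-benzyl compound from the mono- and tri-benzyl compounds by chromatography.
Reagents that add atoms: benzyl bromide, BrCc1ccccc1
Why: Williamson O-benzylation of the symmetric triol is statistical, but the mono-, di- and tri-ethers are easily separated. Nothing here is stereogenic.

**Step 2**
Reactants: 3 3,5-bis(benzyloxy)phenol; 4 potassium persulfate; 5 tetrabutylammonium hydrogen sulfate
Product: 6 tetrabutylammonium 2,6-bis(benzyloxy)-4-hydroxyphenyl sulfate
Conditions: (i) K2S2O8 (1.1 equiv), aq. NaOH, pyridine/H2O, 0 °C → rt, 24–48 h; (ii) neutralise to pH ~7 with aq. NH4Cl, add Bu4NHSO4, extract with CH2Cl2. No acid hydrolysis, so the sulfate is kept.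
Reagents that add atoms: K2S2O8, [K+].[K+].[O-]S(=O)(=O)OOS(=O)(=O)[O-]; Bu4NHSO4, CCCC[N+](CCCC)(CCCC)CCCC.OS(=O)(=O)[O-]
Why: Elbs persulfate oxidation attacks the phenoxide para position and gives the para-hydroxyaryl sulfate directly, placing the O-SO3⁻ at the future C6 with no stereocentre involved. Proposed new method: this is a regiospecific installation of the flavone 6-sulfate by Elbs oxidation on a hindered 3,5-dialkoxyphenoxide. The mechanism is electrophilic attack of S2O8²⁻ at the most activated para carbon (flanked by two OBn groups), followed by rearomatisation. The closest known reaction is the Elbs persulfate oxidation of o-substituted phenols to hydroquinone monosulfates.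

**Step 3**
Reactants: 6 TBA 2,6-bis(benzyloxy)-4-hydroxyphenyl sulfate; 7 N-iodosuccinimide (1.0 equiv)
Product: 8 TBA 2,6-bis(benzyloxy)-4-hydroxy-3-iodophenyl sulfate
Conditions: NIS, MeCN, −20 → 0 °C, dark, 1–2 h
Reagents that add atoms: NIS, O=C1CCC(=O)N1I
Why: Electrophilic aromatic iodination occurs ortho to the free OH. The two ortho positions are equivalent, and the para position is blocked by the sulfate, so the product is a single regioisomer and achiral.

**Step 4**
Reactants: 9 3,4-bis(benzyloxy)benzaldehyde; 10 dimethyl (1-diazo-2-oxopropyl)phosphonate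
Product: 11 4-ethynyl-1,2-bis(benzyloxy)benzene
Conditions: K2CO3, MeOH, rt, 12 h
Reagents that add atoms: Ohira–Bestmann reagent, COP(=O)(OC)C(=[N+]=[N-])C(C)=O
Why: Ohira–Bestmann homologation converts the aldehyde to the terminal alkyne under mild base, so the benzyl ethers are untouched.

**Step 5**
Reactants: 8 iodophenol sulfate; 11 alkyne; 12 carbon monoxide
Product: 13 TBA 5,7-bis(benzyloxy)-2-[3,4-bis(benzyloxy)phenyl]-4-oxo-4H-chromen-6-yl sulfate
Conditions: PdCl2(PPh3)2 (5 mol %), Et3N (3 equiv), CO (balloon, 1 atm), DMF, 80 °C, 12 h, copper-free
Reagents that add atoms: carbon monoxide, [C-]#[O+]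
Why: Oxidative addition of Ar–I, CO insertion, alkynylation and reductive elimination give the 2'-hydroxyaryl ynone, which cyclises by 6-endo-dig oxa-Michael addition (carbonylative Sonogashira/annulation). The C2=C3 alkene is sp2, so no stereocentre arises. Proposed new method: this applies carbonylative flavone annulation to a di-ortho-substituted, electron-rich iodophenol bearing an organic-soluble aryl sulfate salt. The copper-free conditions and CO pressure disfavour the competing 2-arylbenzofuran, and the closest known reaction is the carbonylative Sonogashira annulation of o-iodophenols to flavones.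

**Step 6**
Reactants: 13 protected flavone sulfate
Product: 14 TBA salt of the target
Conditions: H2 (1 atm), 10% Pd/C, THF/MeOH 1:1, rt, 6–12 h, monitored by LCMS
Reagents that add atoms: none (H2 only)
Why: Catalytic hydrogenolysis removes all four benzyl ethers (toluene is lost). Aryl sulfate monoesters are inert to H2/Pd and the conjugated flavone C2=C3 survives short reaction times.

**Step 7**
Reactants: 14 TBA salt of the target
Product: 15 target (free acid)
Conditions: Dowex 50W-X8 (H+ form), H2O/MeOH, 4 °C, quick elution, then lyophilise
Reagents that add atoms: none (H+ from the resin only)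
Why: Cation exchange replaces Bu4N+ with H+ and is kept cold and short to avoid acid hydrolysis of the aryl sulfate. For storage, neutralise to the K salt with KHCO3.

## Compound list
1 | phloroglucinol | Oc1cc(O)cc(O)c1 | starting material
2 | benzyl bromide | BrCc1ccccc1 | starting material
3 | 3,5-bis(benzyloxy)phenol | Oc1cc(OCc2ccccc2)cc(OCc2ccccc2)c1 | intermediate
4 | potassium persulfate | [K+].[K+].[O-]S(=O)(=O)OOS(=O)(=O)[O-] | starting material
5 | tetrabutylammonium hydrogen sulfate | CCCC[N+](CCCC)(CCCC)CCCC.OS(=O)(=O)[O-] | starting material
6 | TBA 2,6-bis(benzyloxy)-4-hydroxyphenyl sulfate | CCCC[N+](CCCC)(CCCC)CCCC.[O-]S(=O)(=O)Oc1c(OCc2ccccc2)cc(O)cc1OCc1ccccc1 | intermediate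
7 | N-iodosuccinimide | O=C1CCC(=O)N1I | starting material
8 | TBA 2,6-bis(benzyloxy)-4-hydroxy-3-iodophenyl sulfate | CCCC[N+](CCCC)(CCCC)CCCC.[O-]S(=O)(=O)Oc1c(OCc2ccccc2)c(I)c(O)cc1OCc1ccccc1 | intermediate
9 | 3,4-bis(benzyloxy)benzaldehyde | O=Cc1ccc(OCc2ccccc2)c(OCc2ccccc2)c1 | starting material
10 | dimethyl (1-diazo-2-oxopropyl)phosphonate | COP(=O)(OC)C(=[N+]=[N-])C(C)=O | starting material
11 | 4-ethynyl-1,2-bis(benzyloxy)benzene | C#Cc1ccc(OCc2ccccc2)c(OCc2ccccc2)c1 | intermediate
12 | carbon monoxide | [C-]#[O+] | starting material
13 | TBA 5,7-bis(benzyloxy)-2-[3,4-bis(benzyloxy)phenyl]-4-oxochromen-6-yl sulfate | CCCC[N+](CCCC)(CCCC)CCCC.[O-]S(=O)(=O)Oc1c(OCc2ccccc2)cc2oc(-c3ccc(OCc4ccccc4)c(OCc4ccccc4)c3)cc(=O)c2c1OCc1ccccc1 | intermediate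
14 | TBA salt of the target | CCCC[N+](CCCC)(CCCC)CCCC.[O-]S(=O)(=O)Oc1c(O)cc2oc(-c3ccc(O)c(O)c3)cc(=O)c2c1O | intermediate
15 | target (achiral) | O=c1cc(-c2ccc(O)c(O)c2)oc2cc(O)c(OS(=O)(=O)O)c(O)c12 | target

## Totals
- Total steps: 7, including the one-step alkyne branch.
- Longest linear sequence: 6 steps (phloroglucinol → 3 → 6 → 8 → 13 → 14 → 15).

## Three steps most likely to fail
1. **Step 2 (Elbs oxidation).** The yield may be low (about 20–40%), and ortho attack next to the phenoxide could compete with para attack. Fallback: abandon the Elbs sulfate and use a classical A-ring route. Build 2-hydroxy-4,6-bis(benzyloxy)-5-(PMB-oxy)acetophenone, then Claisen–Schmidt condensation with 9 and I2/DMSO oxidative cyclisation to the flavone. Remove the PMB group, sulfate the free 6-OH with SO3·pyridine, and finish with H2/Pd-C.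
2. **Step 5 (carbonylative annulation).** The di-ortho-substituted electron-rich iodide may react slowly, or the 2-arylbenzofuran (non-carbonylative) product may dominate. Fallback: change to a stepwise chalcone route. Stille coupling of 8 with (1-ethoxyvinyl)tributyltin and hydrolysis gives the 2'-hydroxyacetophenone sulfate. Claisen–Schmidt condensation with 9 then gives the chalcone, and I2/DMSO oxidative cyclisation gives 13.
3. **Step 1 (statistical dibenzylation).** The yield may be low, and C-benzylation of phloroglucinol may compete. Fallback: start from 3,5-dihydroxybenzaldehyde. Bis-benzylate it, do a Baeyer–Venkataraman-type mCPBA oxidation to the aryl formate, and hydrolyse with K2CO3/MeOH to give 3.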